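**Retrosynthetic overview**

1. The dioxane ring is closed last, at the bond between ring oxygen O4 and the benzylic carbon C3 (benzodioxin numbering). The acyclic precursor carries C3 as a CH2 group (one oxidation level lower) and only one stereocentre. Ag2O converts it into the p-quinone methide of the presumed biosynthesis (8–O–4′ coupling of a sinapyl with a caffeyl unit), and the ortho phenol of ring B adds to it 6-exo.
2. Enabling feature: ring A is a 4-hydroxy-3,5-dimethoxyphenyl ring bonded to C3. Its free para phenol with both ortho positions blocked by OMe gives the quinone methide cleanly, with C3 as the electrophilic exocyclic carbon, and the phenolic oxygen of ring B sits five atoms from C3.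
3. Precursor: the aryl–O1 bond comes from SNAr of a secondary alkoxide on 4-fluoro-3-(methoxymethoxy)benzaldehyde (fluorine para to the formyl group). The enal comes from a Wittig two-carbon homologation, and one acid step frees every masked group.
4. The C2 stereocentre is bought as (R)-trityl glycidyl ether, opened at its CH2 terminus by the syringyl Grignard reagent.
5. Ring order: rings A and B are bought as arenes; the 1,4-dioxane ring is the only ring formed (step 7).

Key step: step 7

Remark: the olefination product 10 is expected as a mixture of alkene isomers and is written without alkene geometry; both isomers should converge on the E-enal in step 6.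

**Route**

Step 1
Reactants: 1 4-bromo-2,6-dimethoxyphenol
Product: 2 5-bromo-1,3-dimethoxy-2-(methoxymethoxy)benzene
Conditions: MOMCl, iPr2NEt, CH2Cl2, 0 °C → rt
Reagents that add atoms: chloromethyl methyl ether, COCCl
Why: Williamson-type O-alkylation (MOM protection) of the hindered phenol with the reactive α-chloro ether should mask it for the Grignard and alkoxide steps.

Step 2
Reactants: 2 5-bromo-1,3-dimethoxy-2-(methoxymethoxy)benzene; 3 (2R)-2-[(triphenylmethoxy)methyl]oxirane [(R)-trityl glycidyl ether, the trityl ether of (S)-glycidol]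
Product: 5 (2R)-1-[3,5-dimethoxy-4-(methoxymethoxy)phenyl]-3-(triphenylmethoxy)propan-2-ol, via arylmagnesium bromide 4 (not isolated)
Conditions: Mg, THF, 45 °C; then CuI (10 mol %), 3, −30 → 0 °C; H2O
Reagents that add atoms: none
Why: The CuI-catalysed Grignard opening of a terminal epoxide is an SN2 attack at the unsubstituted CH2 carbon, so the stereocentre of 3 is untouched and becomes C2 of the target; the trityl ether is inert and cannot migrate.

Step 3
Reactants: 6 4-fluoro-3-hydroxybenzaldehyde
Product: 7 4-fluoro-3-(methoxymethoxy)benzaldehyde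
Conditions: MOMCl, iPr2NEt, CH2Cl2, 0 °C → rt
Reagents that add atoms: chloromethyl methyl ether, COCCl
Why: MOM protection (O-alkylation) keeps the phenol from forming a deactivating phenoxide in the following substitution.

Step 4
Reactants: 5 (2R)-1-[3,5-dimethoxy-4-(methoxymethoxy)phenyl]-3-(triphenylmethoxy)propan-2-ol; 7 4-fluoro-3-(methoxymethoxy)benzaldehyde
Product: 9 4-{[(2R)-1-[3,5-dimethoxy-4-(methoxymethoxy)phenyl]-3-(triphenylmethoxy)propan-2-yl]oxy}-3-(methoxymethoxy)benzaldehyde, via potassium alkoxide 8 (not isolated)
Conditions: KN(SiMe3)2, THF, −20 °C; then 7, DMF, −20 °C → rt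
Reagents that add atoms: none
Why: Nucleophilic aromatic substitution (SNAr, addition–elimination) displaces the fluoride para to the formyl group; the C–O bond at the stereocentre is not broken, so its configuration is retained, and this places the ether oxygen para to the future enal.

Step 5
Reactants: 9 4-{[(2R)-1-[3,5-dimethoxy-4-(methoxymethoxy)phenyl]-3-(triphenylmethoxy)propan-2-yl]oxy}-3-(methoxymethoxy)benzaldehyde
Product: 10 2-[2-(4-{[(2R)-1-[3,5-dimethoxy-4-(methoxymethoxy)phenyl]-3-(triphenylmethoxy)propan-2-yl]oxy}-3-(methoxymethoxy)phenyl)ethenyl]-1,3-dioxolane (E/Z mixture)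
Conditions: (1,3-dioxolan-2-ylmethyl)triphenylphosphonium bromide, KOtBu, THF, 0 °C → rt
Reagents that add atoms: (1,3-dioxolan-2-ylmethyl)triphenylphosphonium bromide, [Br-].C1COC(O1)C[P+](c1ccccc1)(c1ccccc1)c1ccccc1
Why: Wittig two-carbon homologation of the non-enolisable aryl aldehyde with the acetal-masked formylmethylene ylide should install the enal carbons; alkene geometry is corrected in step 6.

Step 6
Reactants: 10 2-[2-(4-{[(2R)-1-[3,5-dimethoxy-4-(methoxymethoxy)phenyl]-3-(triphenylmethoxy)propan-2-yl]oxy}-3-(methoxymethoxy)phenyl)ethenyl]-1,3-dioxolane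
Product: 11 (2E)-3-(3-hydroxy-4-{[(2R)-1-hydroxy-3-(4-hydroxy-3,5-dimethoxyphenyl)propan-2-yl]oxy}phenyl)prop-2-enal
Conditions: 3 M aq HCl, THF, 50 °C
Reagents that add atoms: water, O
Why: A single acid hydrolysis should cleave the dioxolane, the trityl ether and both aryl MOM acetals, with the enal equilibrating to the conjugated E isomer; the stereocentre has no ionisable neighbour and is not affected.

Step 7
Reactants: 11 (2E)-3-(3-hydroxy-4-{[(2R)-1-hydroxy-3-(4-hydroxy-3,5-dimethoxyphenyl)propan-2-yl]oxy}phenyl)prop-2-enal
Product: 13 (2E)-3-[(2S,3S)-3-(4-hydroxy-3,5-dimethoxyphenyl)-2-(hydroxymethyl)-2,3-dihydro-1,4-benzodioxin-6-yl]prop-2-enal, via p-quinone methide 12 (not isolated)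
Conditions: Ag2O (1.5 equiv), CH2Cl2/acetone, rt, dark, argon
Reagents that add atoms: none
Why: Ag2O should oxidise only the ring A phenol (a 4-alkyl-2,6-dimethoxyphenol, the most electron-rich arene, with no free ortho position for radical coupling) in two one-electron steps with loss of a benzylic proton, giving p-quinone methide 12, the intermediate that 8–O–4′ radical coupling of a sinapyl and a caffeyl unit would give in the presumed biosynthesis. The closest known reaction types are the Ag2O dehydrogenation of 4-alkyl-2,6-dimethoxyphenols to p-quinone methides and the oxidative cyclisation of phenol-tethered 4-alkylphenols to flavans and related cyclic benzylic ethers. The dioxane ring closes by 6-exo-trig oxa-1,6-addition (vinylogous oxa-Michael) of the ring B phenol oxygen to the exocyclic methide carbon, which rearomatises ring A. The new benzylic stereocentre C3 is controlled by the existing C2 centre through a chair-like transition state with the CH2OH group and the quinone methide ring both pseudo-equatorial, which should give the trans (2S,3S) isomer; because a phenolic benzyl aryl ether can reopen to the planar quinone methide, any cis isomer should drain to the trans product. The step needs chemoselective oxidation of ring A over the ring B phenol, secured by the two methoxy groups on ring A and the electron-withdrawing enal on ring B. It also needs O-attack by the phenol rather than by the primary alcohol or a ring carbon, secured by the six-membered ring size (the alcohol could only form an oxetane).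

**Compound list**

1 | 4-bromo-2,6-dimethoxyphenol | COc1cc(Br)cc(OC)c1O | starting material
2 | 5-bromo-1,3-dimethoxy-2-(methoxymethoxy)benzene | COCOc1c(OC)cc(Br)cc1OC | intermediate
3 | (2R)-2-[(triphenylmethoxy)methyl]oxirane | C1[C@H](COC(c2ccccc2)(c2ccccc2)c2ccccc2)O1 | starting material
4 | [3,5-dimethoxy-4-(methoxymethoxy)phenyl]magnesium bromide | COCOc1c(OC)cc([Mg]Br)cc1OC | intermediate
5 | (2R)-1-[3,5-dimethoxy-4-(methoxymethoxy)phenyl]-3-(triphenylmethoxy)propan-2-ol | COCOc1c(OC)cc(C[C@H](COC(c2ccccc2)(c2ccccc2)c2ccccc2)O)cc1OC | intermediate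
6 | 4-fluoro-3-hydroxybenzaldehyde | O=Cc1ccc(F)c(O)c1 | starting material
7 | 4-fluoro-3-(methoxymethoxy)benzaldehyde | COCOc1cc(C=O)ccc1F | intermediate
8 | potassium (2R)-1-[3,5-dimethoxy-4-(methoxymethoxy)phenyl]-3-(triphenylmethoxy)propan-2-olate | COCOc1c(OC)cc(C[C@H](COC(c2ccccc2)(c2ccccc2)c2ccccc2)[O-])cc1OC.[K+] | intermediate
9 | 4-{[(2R)-1-[3,5-dimethoxy-4-(methoxymethoxy)phenyl]-3-(triphenylmethoxy)propan-2-yl]oxy}-3-(methoxymethoxy)benzaldehyde | COCOc1c(OC)cc(C[C@H](COC(c2ccccc2)(c2ccccc2)c2ccccc2)Oc2ccc(C=O)cc2OCOC)cc1OC | intermediate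
10 | 2-[2-(4-{[(2R)-1-[3,5-dimethoxy-4-(methoxymethoxy)phenyl]-3-(triphenylmethoxy)propan-2-yl]oxy}-3-(methoxymethoxy)phenyl)ethenyl]-1,3-dioxolane (E/Z mixture) | COCOc1c(OC)cc(C[C@H](COC(c2ccccc2)(c2ccccc2)c2ccccc2)Oc2ccc(C=CC3OCCO3)cc2OCOC)cc1OC | intermediate
11 | (2E)-3-(3-hydroxy-4-{[(2R)-1-hydroxy-3-(4-hydroxy-3,5-dimethoxyphenyl)propan-2-yl]oxy}phenyl)prop-2-enal | COc1cc(C[C@H](CO)Oc2ccc(/C=C/C=O)cc2O)cc(OC)c1O | intermediate
12 | 4-{(2R)-3-hydroxy-2-[2-hydroxy-4-[(1E)-3-oxoprop-1-en-1-yl]phenoxy]propylidene}-2,6-dimethoxycyclohexa-2,5-dien-1-one | COC1=CC(=C[C@H](CO)Oc2ccc(/C=C/C=O)cc2O)C=C(OC)C1=O | intermediate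
13 | (2E)-3-[(2S,3S)-3-(4-hydroxy-3,5-dimethoxyphenyl)-2-(hydroxymethyl)-2,3-dihydro-1,4-benzodioxin-6-yl]prop-2-enal | COc1cc([C@@H]2Oc3cc(/C=C/C=O)ccc3O[C@H]2CO)cc(OC)c1O | target

**Summary**

Total step count: 7. Longest linear sequence: 6 steps (steps 1, 2, 4, 5, 6, 7); step 3 is a one-step side branch.

Steps most likely to fail:

Step 7. The oxidation may not stay on ring A (the ring B phenol or the product phenol may be oxidised further). The quinone methide may tautomerise to the aryl enol ether before closure, or kinetic closure may give incomplete trans selectivity. Fallback, from 11 back to 13: oxidation and ring closure are separated. DDQ (1 equiv) in CH2Cl2/MeOH at 0 °C should generate the quinone methide and let methanol intercept it, giving the isolable benzylic ether (2E)-3-(3-hydroxy-4-{[(2S)-3-hydroxy-1-(4-hydroxy-3,5-dimethoxyphenyl)-1-methoxypropan-2-yl]oxy}phenyl)prop-2-enal F1 as an epimer mixture at the methoxy-bearing carbon, together with any directly cyclised material. The crude mixture is then treated with catalytic TsOH in MeCN at rt to 40 °C. This is the classical acid-catalysed closure of a β-aryl ether benzylic ether: the p-hydroxybenzyl ether ionises reversibly, and closure under equilibrating conditions should funnel both epimers and any cis product to trans 13.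

Step 4. The hindered secondary alkoxide may add to the formyl group or transfer hydride to it (Meerwein–Ponndorf–Verley-type reduction) faster than it displaces fluoride. Fallback, from 5 back to 9: the electrophile is changed to a nitrile, which cannot undergo these carbonyl side reactions. 4-Fluoro-3-(methoxymethoxy)benzonitrile F2 is made from commercial 4-fluoro-3-hydroxybenzonitrile with MOMCl and iPr2NEt. SNAr with the potassium alkoxide of 5 (KN(SiMe3)2, THF/DMF) should give 4-{[(2R)-1-[3,5-dimethoxy-4-(methoxymethoxy)phenyl]-3-(triphenylmethoxy)propan-2-yl]oxy}-3-(methoxymethoxy)benzonitrile F3. Partial reduction with iBu2AlH in toluene at −78 °C and hydrolytic work-up then gives aldehyde 9.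

Step 6. Cleaving two aryl MOM ethers needs acid and heat that the freed enal may not tolerate (acetalisation, conjugate addition, reaction with liberated formaldehyde). Fallback, from 9 back to 11: the order is inverted so that no enal is present during deprotection. Aldehyde 9 is deprotected first (3 M aq HCl, THF, 50 °C) to 3-hydroxy-4-{[(2R)-1-hydroxy-3-(4-hydroxy-3,5-dimethoxyphenyl)propan-2-yl]oxy}benzaldehyde F4. This is then homologated under neutral conditions with the stabilised ylide (triphenylphosphoranylidene)acetaldehyde in toluene at 80 °C, which tolerates free phenols and should give E-enal 11 directly.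

**Further compounds**

F1 | step 7 | (2E)-3-(3-hydroxy-4-{[(2S)-3-hydroxy-1-(4-hydroxy-3,5-dimethoxyphenyl)-1-methoxypropan-2-yl]oxy}phenyl)prop-2-enal (epimer mixture at the methoxy-bearing carbon) | COc1cc(C(OC)[C@H](CO)Oc2ccc(/C=C/C=O)cc2O)cc(OC)c1O
F2 | step 4 | 4-fluoro-3-(methoxymethoxy)benzonitrile | COCOc1cc(C#N)ccc1F
F3 | step 4 | 4-{[(2R)-1-[3,5-dimethoxy-4-(methoxymethoxy)phenyl]-3-(triphenylmethoxy)propan-2-yl]oxy}-3-(methoxymethoxy)benzonitrile | COCOc1c(OC)cc(C[C@H](COC(c2ccccc2)(c2ccccc2)c2ccccc2)Oc2ccc(C#N)cc2OCOC)cc1OC
F4 | step 6 | 3-hydroxy-4-{[(2R)-1-hydroxy-3-(4-hydroxy-3,5-dimethoxyphenyl)propan-2-yl]oxy}benzaldehyde | COc1cc(C[C@H](CO)Oc2ccc(C=O)cc2O)cc(OC)c1O
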